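**Retrosynthetic overview**
1. The γ-lactone is opened to a spiro-oxetane (20): the last step inserts CO into one of its two CH2–O bonds (four- to five-membered ring expansion), which also sets C13.
2. The tetrahydrofuran of 20 comes from a 5-exo oxa-Michael addition of a C13 alcohol to an 8-en-7-one (sets C8 and C9); the 6β-hydroxy-7-ketone comes from a 6-ketone by hydride attack on the α face.
3. C9–C11 is disconnected by a B-alkyl Suzuki coupling between cyclohexenyl triflate 10 and 3-vinyloxetan-3-ol 12 (from oxetan-3-one).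
4. Triflate 10 comes from (S)-Hajos–Parrish ketone 5: diazoethane expands the cyclopentanone to the six-membered ring B and brings in C8 with its methyl; then gem-dimethylation and 3β-reduction.
5. Ring order: ring A (proline Robinson annulation), ring B (five- to six-membered ring expansion), tetrahydrofuran (oxa-Michael), lactone (carbonylative ring expansion of the oxetane).

Assumption: decalin positions carry labdane numbers (C1–C10; C4 gem-dimethyl, C10 angular methyl, C17 on C8; side chain C11–C16), β is the face of the C10 methyl, and diazoethane is used as a freshly made ether solution from commercial N-ethyl-N-nitrosourea and KOH.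

**Step 1**
Reactants: 1 (2-methylcyclopentane-1,3-dione) + 2 (methyl vinyl ketone)
Product: 5 (S)-Hajos–Parrish ketone (7aS)-7a-methyl-2,3,7,7a-tetrahydro-1H-indene-1,5(6H)-dione, via triketone 3 (not isolated), via cis-ketol 4 (not isolated)
Conditions: 2 (1.5 equiv), AcOH (cat.), H2O, 70 °C; evaporate; L-proline (3 mol%), DMF, 20 °C; then H2SO4 (cat.), 95 °C
Reagents that add atoms: none
Why: Robinson annulation in the Hajos–Parrish–Eder–Sauer–Wiechert form: after the Michael addition the L-proline enamine aldol picks one of the two enantiotopic ring carbonyls and fixes the quaternary carbon as S (the later 10β-methyl), and acid dehydrates the ketol.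

**Step 2**
Reactants: 5 ((S)-Hajos–Parrish ketone)
Product: 6 (10S)-8,10-dimethyldecal-4-ene-3,9-dione (ring B now six-membered; C8 epimer mixture)
Conditions: CH3CHN2 (1.3 equiv, Et2O), Sc(OTf)3 (5 mol%), CH2Cl2, −78 °C
Reagents that add atoms: diazoethane, CC=[N+]=[N-]
Why: Büchner–Curtius–Schlotterbeck (Tiffeneau–Demjanov-type) ring expansion: diazoethane adds to the activated saturated ketone (the enone is less electrophilic), the less substituted CH2 migrates with loss of N2 so that CH(CH3) is inserted between C9 and C7, and the product, flanked by a quaternary and a tertiary carbon, resists a second insertion; the C8 epimers converge in step 5.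

**Step 3**
Reactants: 6 (ring-expanded enedione)
Product: 7 (10S)-4,4,8,10-tetramethyldecal-5-ene-3,9-dione (C8 epimers)
Conditions: KOtBu (2.3 equiv), MeI (5 equiv), t-BuOH/THF, 0 → 23 °C
Reagents that add atoms: iodomethane, CI
Why: Deconjugative α,α-dialkylation of the enone through its extended dienolate: two methylations at C4 leave the olefin at C5=C6, while the hindered tertiary C8–H next to the C9 ketone alkylates far more slowly.

**Step 4**
Reactants: 7 (gem-dimethyl enedione)
Product: 9 3β-acetoxy-4,4,8,10-tetramethyldecal-5-en-9-one, via 3β-alcohol 8 (not isolated)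
Conditions: NaBH4 (0.5 equiv), MeOH/CH2Cl2, −20 °C; acetone, evaporate; Ac2O, pyridine, DMAP (cat.), 23 °C
Reagents that add atoms: acetic anhydride, CC(=O)OC(C)=O
Why: Hydride reduction by axial attack on the α face (the equatorial path is blocked by the C4 methyls) gives the equatorial 3β-alcohol (3S) and spares the doubly α-branched C9 ketone; acetylation of the crude alcohol installs the acetate of the target.

**Step 5**
Reactants: 9 (3β-acetoxy ketone)
Product: 10 3β-acetoxy-4,4,8,10-tetramethyldecala-5,8-dien-9-yl trifluoromethanesulfonate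
Conditions: Tf2O (1.5 equiv), 2,6-di-tert-butyl-4-methylpyridine (2 equiv), CH2Cl2, 0 → 23 °C
Reagents that add atoms: triflic anhydride, O=S(=O)(OS(=O)(=O)C(F)(F)F)C(F)(F)F
Why: Enol triflate formation under non-basic Stang conditions: C8–H is the only enolisable position, so the tetrasubstituted C8=C9 triflate forms regiospecifically (same class as 2,6,6-trimethylcyclohexenyl triflate) and the acetate is untouched.

**Step 6**
Reactants: 11 (oxetan-3-one)
Product: 12 3-ethenyloxetan-3-ol
Conditions: CH2=CHMgBr (1.2 equiv), THF, −78 → 0 °C; H2O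
Reagents that add atoms: vinylmagnesium bromide, C=C[Mg]Br
Why: Grignard 1,2-addition to an unhindered strained ketone; the product is achiral, and its two oxetane CH2 groups become the lactone carbons C14 and C16.

**Step 7**
Reactants: 12 (3-ethenyloxetan-3-ol) + 10 (dienyl triflate)
Product: 14 3β-acetoxy-9-[2-(3-hydroxyoxetan-3-yl)ethyl]-4,4,8,10-tetramethyldecala-5,8-diene, via alkylborane 13 (not isolated)
Conditions: 12, 9-BBN (2.2 equiv), THF, 0 → 23 °C; then 10, Pd(dppf)Cl2 (10 mol%), AsPh3 (10 mol%), K3PO4 (3 M aq), DMF/THF, 50 °C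
Reagents that add atoms: none
Why: Anti-Markovnikov hydroboration of the vinyl group followed by B-alkyl Suzuki–Miyaura coupling with the hindered cyclohexenyl triflate forms C9–C11; no stereocenter is created and the acetate survives the phosphate base.

**Step 8**
Reactants: 14 (diene alcohol)
Product: 16 3β-acetoxy-9-[2-(3-hydroxyoxetan-3-yl)ethyl]-4,4,8,10-tetramethyl-5α-decal-8-en-6-one, via 6α-alkylborane 15 (not isolated)
Conditions: BH3·SMe2 (4 equiv), CH2Cl2, 0 → 35 °C; MeOH; then pyridinium chlorochromate [C5H5NH][CrO3Cl] (6 equiv), NaOAc, 4 Å sieves, CH2Cl2, 40 °C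
Reagents that add atoms: pyridinium chlorochromate, [O-][Cr](=O)(=O)Cl.c1cc[nH+]cc1
Why: Brown hydroboration of the trisubstituted C5=C6 olefin from the α face (the β face is shielded by the C10 and 4β methyls) puts H on C5 (trans-decalin, 5R) and boron on C6, and chlorochromate oxidises the C–B bond directly to the ketone; the tetrasubstituted C8=C9 olefin next to quaternary C10 is inert to borane, and trans fusion is also the thermodynamic one for this ketone.

**Step 9**
Reactants: 16 (6-ketone)
Product: 18 3β-acetoxy-6β,7-dihydroxy-9-[2-(3-hydroxyoxetan-3-yl)ethyl]-4,4,8,10-tetramethyl-5α-decal-8-ene (C7 epimers), via 7-hydroxy-6-ketone 17 (not isolated)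
Conditions: KN(SiMe3)2 (2.2 equiv), THF, −78 °C; 2-(phenylsulfonyl)-3-phenyloxaziridine (1.2 equiv), −78 °C; then MeOH, NaBH4 (3 equiv), −78 → −20 °C; AcOH
Reagents that add atoms: 2-(phenylsulfonyl)-3-phenyloxaziridine, O=S(=O)(c1ccccc1)N1OC1c1ccccc1
Why: Davis α-hydroxylation of the potassium dienolate at C7 (the doubly activated allylic CH2; C5–H is too hindered), then borohydride reduction of the C6 ketone in the same flask from the open α face (the β face is blocked by the syn-axial 4β and C10 methyls) gives the axial 6β-alcohol (6S) before the sensitive ketol can isomerise; the C7 configuration is erased in step 10.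

**Step 10**
Reactants: 18 (6β,7-diol)
Product: 20 (3S,5S,6S,8S,9R,10S)-3-acetoxy-6-hydroxy-4,4,8,10-tetramethyl-7-oxodecalin spiro-fused at C9 to a 2,5-dioxaspiro[3.4]octane (9α,13-epoxide; oxetane at C13), via hydroxy-enone 19 (not isolated)
Conditions: MnO2 (20 equiv), CH2Cl2, 23 °C; filter through Celite; then DBU (0.5 equiv), CH2Cl2, 23 → 40 °C
Reagents that add atoms: none
Why: MnO2 oxidises only the allylic C7 alcohol to the 8-en-7-one, and DBU then triggers a reversible 5-exo-trig oxa-Michael addition of the tertiary alcohol to C9: attack anti to the C10 methyl places oxygen 9α (axial) and C11 equatorial (9R), and protonation at C8 leaves the methyl equatorial (8S), both also the thermodynamic outcome; the equatorial C6–H is poorly aligned for enolisation, so the 6β-alcohol is kept.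

**Step 11**
Reactants: 20 (spiro-oxetane)
Product: 21 (3S,5S,6S,8S,9R,10S,13R)-3-acetoxy-6-hydroxy-7-oxo-9,13-epoxylabdan-15,16-olide (CNP0325396.1)
Conditions: CO (60 bar), [(salcy)Cr(THF)2][Co(CO)4] (10 mol%; the antipode that gives the 13R product; salcy = N,N'-bis(3,5-di-tert-butylsalicylidene)-trans-cyclohexane-1,2-diamine dianion), 1,2-dimethoxyethane, 70 °C
Reagents that add atoms: carbon monoxide, [C-]#[O+]
Why: Proposed new method: catalyst-controlled desymmetrising carbonylative ring expansion of a 3,3-disubstituted oxetane, in which the chiral chromium cation binds the oxetane oxygen (the only strained ether), [Co(CO)4]− opens one of the two diastereotopic CH2–O bonds by backside attack (ring strain offsets the neopentyl position), the alkyl–cobalt undergoes 1,2-alkyl migration to CO and the chromium alkoxide closes onto the acyl–cobalt to release the γ-lactone; opening at the pro-S methylene (the one cis to C10 across the tetrahydrofuran) gives 13R, and the chiral cation makes this choice; the closest known reaction type is Lewis acid/[Co(CO)4]− ion-pair carbonylation of epoxides to β-lactones, including desymmetrisation of meso-epoxides, and the slow carbonylation of parent oxetane to γ-butyrolactone.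

**Compound list**
1 | 2-methylcyclopentane-1,3-dione | CC1C(=O)CCC1=O | starting material
2 | but-3-en-2-one (methyl vinyl ketone) | CC(=O)C=C | starting material
3 | 2-methyl-2-(3-oxobutyl)cyclopentane-1,3-dione | CC(=O)CCC1(C)C(=O)CCC1=O | intermediate
4 | (3aS,7aS)-3a-hydroxy-7a-methylhexahydro-1H-indene-1,5(4H)-dione | O=C1CC[C@@]2(C)[C@@](O)(C1)CCC2=O | intermediate
5 | (7aS)-7a-methyl-2,3,7,7a-tetrahydro-1H-indene-1,5(6H)-dione | O=C1CC[C@@]2(C)C(=C1)CCC2=O | intermediate
6 | (10S)-8,10-dimethyldecal-4-ene-3,9-dione, C8 epimers | O=C1CC[C@@]2(C)C(=C1)CCC(C)C2=O | intermediate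
7 | (10S)-4,4,8,10-tetramethyldecal-5-ene-3,9-dione, C8 epimers | O=C1CC[C@@]2(C)C(=CCC(C)C2=O)C1(C)C | intermediate
8 | 3β-hydroxy-4,4,8,10-tetramethyldecal-5-en-9-one | O[C@H]1CC[C@@]2(C)C(=CCC(C)C2=O)C1(C)C | intermediate
9 | 3β-acetoxy-4,4,8,10-tetramethyldecal-5-en-9-one | CC(=O)O[C@H]1CC[C@@]2(C)C(=CCC(C)C2=O)C1(C)C | intermediate
10 | 3β-acetoxy-4,4,8,10-tetramethyldecala-5,8-dien-9-yl triflate | CC(=O)O[C@H]1CC[C@@]2(C)C(=CCC(C)=C2OS(=O)(=O)C(F)(F)F)C1(C)C | intermediate
11 | oxetan-3-one | O=C1COC1 | starting material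
12 | 3-ethenyloxetan-3-ol | C=CC1(O)COC1 | intermediate
13 | 3-[2-(9-borabicyclo[3.3.1]nonan-9-yl)ethyl]oxetan-3-ol (hydroxyl drawn free; O-borylated in the flask) | OC1(CCB2C3CCCC2CCC3)COC1 | intermediate
14 | 3β-acetoxy-9-[2-(3-hydroxyoxetan-3-yl)ethyl]-4,4,8,10-tetramethyldecala-5,8-diene | CC(=O)O[C@H]1CC[C@@]2(C)C(=CCC(C)=C2CCC2(O)COC2)C1(C)C | intermediate
15 | 6α-boryl-5α-H hydroboration adduct of 14 (drawn as the monoalkylborane) | CC(=O)O[C@H]1CC[C@@]2(C)[C@@H]([C@@H](B)CC(C)=C2CCC2(O)COC2)C1(C)C | intermediate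
16 | 3β-acetoxy-9-[2-(3-hydroxyoxetan-3-yl)ethyl]-4,4,8,10-tetramethyl-5α-decal-8-en-6-one | CC(=O)O[C@H]1CC[C@@]2(C)[C@@H](C(=O)CC(C)=C2CCC2(O)COC2)C1(C)C | intermediate
17 | 7-hydroxy derivative of 16 (C7 epimers) | CC(=O)O[C@H]1CC[C@@]2(C)[C@@H](C(=O)C(O)C(C)=C2CCC2(O)COC2)C1(C)C | intermediate
18 | 6β,7-diol (C7 epimers) | CC(=O)O[C@H]1CC[C@@]2(C)[C@@H]([C@H](O)C(O)C(C)=C2CCC2(O)COC2)C1(C)C | intermediate
19 | 3β-acetoxy-6β-hydroxy-9-[2-(3-hydroxyoxetan-3-yl)ethyl]-4,4,8,10-tetramethyl-5α-decal-8-en-7-one | CC(=O)O[C@H]1CC[C@@]2(C)[C@@H]([C@H](O)C(=O)C(C)=C2CCC2(O)COC2)C1(C)C | intermediate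
20 | (3S,5S,6S,8S,9R,10S) spiro-oxetane: 3β-acetoxy-6β-hydroxy-7-oxo-9α,13-epoxide with C13 in an oxetane | CC(=O)O[C@H]1CC[C@@]2(C)[C@@H]([C@H](O)C(=O)[C@@H](C)[C@]23CCC2(COC2)O3)C1(C)C | intermediate
21 | (3S,5S,6S,8S,9R,10S,13R)-3-acetoxy-6-hydroxy-7-oxo-9,13-epoxylabdan-15,16-olide | CC(=O)O[C@H]1CC[C@@]2(C)[C@@H]([C@H](O)C(=O)[C@@H](C)[C@]23CC[C@@]2(COC(=O)C2)O3)C1(C)C | target

**Step count and risks**
Total: 11 steps. Longest linear sequence: 10 steps (steps 1–5 and 7–11; step 6 is the side branch).

The three steps most likely to fail are steps 11, 7 and 3.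

Step 11 (the proposed new carbonylation) may be too slow at the neopentyl CH2 or may not discriminate the two methylenes. The fallback sets out from 20 and uses known chemistry. LiI with BF3·OEt2 at −78 °C opens the oxetane to the γ-iodo alcohols; the epimer with CH2I cis to C10, the iodo alcohol F7, is separated by HPLC. Atom-transfer radical carbonylation with lactonisation (CO, Pd(PPh3)4, light, K2CO3) then closes the lactone, which is indifferent to the neopentyl position, and the route comes back at 21.

Step 7 may fail at transmetalation or reductive elimination on the hindered triflate flanked by quaternary C10. The fallback sets out from 10 and 11. HC≡CMgBr adds to 11 to give 3-ethynyloxetan-3-ol F5. Sonogashira coupling of 10 with F5 (Pd(PPh3)4, CuI, i-Pr2NH, DMF) gives the slim enyne F6. Hydrogenation with RhCl(PPh3)3 saturates only the triple bond, and the route comes back at 14.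

Step 3 may give some methylation at C8 or base cleavage at the unprotected C9 ketone. The fallback sets out from 6. Selective ketalisation of the saturated ketone (ethylene glycol, TsOH, 4 Å sieves) gives the C9 dioxolane F1. KOtBu/MeI gives the gem-dimethyl Δ5 ketal F2, NaBH4 gives the 3β-alcohol F3 and Ac2O/pyridine gives the acetate F4. Aqueous HCl in THF removes the dioxolane and the route comes back at 9, bypassing 7 and 8.

Further compounds
F1 | step 3 | (10S)-8,10-dimethyldecal-4-ene-3,9-dione 9-(ethylene ketal), C8 epimers | O=C1CC[C@@]2(C)C(=C1)CCC(C)C23OCCO3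
F2 | step 3 | (10S)-4,4,8,10-tetramethyldecal-5-ene-3,9-dione 9-(ethylene ketal) | O=C1CC[C@@]2(C)C(=CCC(C)C23OCCO3)C1(C)C
F3 | step 3 | 3β-hydroxy-4,4,8,10-tetramethyldecal-5-en-9-one ethylene ketal | O[C@H]1CC[C@@]2(C)C(=CCC(C)C23OCCO3)C1(C)C
F4 | step 3 | 3β-acetoxy-4,4,8,10-tetramethyldecal-5-en-9-one ethylene ketal | CC(=O)O[C@H]1CC[C@@]2(C)C(=CCC(C)C23OCCO3)C1(C)C
F5 | step 7 | 3-ethynyloxetan-3-ol | C#CC1(O)COC1
F6 | step 7 | 3β-acetoxy-9-[(3-hydroxyoxetan-3-yl)ethynyl]-4,4,8,10-tetramethyldecala-5,8-diene | CC(=O)O[C@H]1CC[C@@]2(C)C(=CCC(C)=C2C#CC2(O)COC2)C1(C)C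
F7 | step 11 | 3β-acetoxy-6β-hydroxy-7-oxo-9α,13-epoxide bearing CH2I (cis to C10) and CH2OH on C13 | CC(=O)O[C@H]1CC[C@@]2(C)[C@@H]([C@H](O)C(=O)[C@@H](C)[C@]23CC[C@@](CI)(CO)O3)C1(C)C
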